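## Structural features

The target is a C20 dibromide with three rings. Ring A is a cyclohex-2-enone (C1, C2=O, C3=C4, C4a, C8a), trans-fused to the cyclohexane ring B (C4a to C8a): the angular C4a hydroxyl and the C8a methyl are anti. The cyclopentane ring C hangs on C3 through the single bond C3–C1'. Ring B carries four contiguous stereocentres, C8 (CHBr), C8a (quaternary, methyl), C4a (tertiary carbinol) and C5 (tertiary carbinol, methyl); the two hydroxyls are trans-diaxial and the bromine is equatorial, cis to the C8a methyl. Ring C carries C1' (quaternary, methyl) and C3' (CHBr), 1,3-related across the gem-dimethyl carbon C2', with bromine trans to the C1' methyl. Fragile groups are the tertiary allylic C4a hydroxyl of the γ-hydroxy enone, the vicinal ditertiary diol (dehydration, pinacol shift) and two secondary neopentyl bromides (E2, hydrogenolysis, halogen–metal exchange). The real difficulty is twofold: each quaternary carbon (C1', C8a) sits beside a brominated methine, and the C3–C1' single bond relays no stereochemical information between ring C and the decalin, so each half must be set in the absolute sense on its own. The key step uses the 1,3 relationship in ring C: an oxygen at C3' lies two ring bonds from C1', so as a zinc alkoxide it can deliver the carbon that becomes the C1' methyl to its own face, and is afterwards inverted to the bromide.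

## Logic of the disconnections

**35 ⇒ 34 ⇒ 33.** The C5–O and C4a–O bonds are removed back to the C4a=C5 olefin of a linear dienone. A trans-diaxial diol is the signature of an epoxide opened with inversion at one carbon, and both centres can be read from the angular C8a methyl. This takes two stereocentres and both acid-sensitive carbinols out of every earlier step. The forward demand is epoxidation of the γ,δ-olefin only, anti to the C8a methyl, and opening at C5 and not at C4a.

**33 ⇒ 32.** C8–Br is traced to C8–OH of opposite configuration. Oxygen is what a desymmetrising ketone reduction delivers, and a C8 bromide could not survive the C1 enolate used for fragment union (1,3-elimination to a cyclopropane). The demand is an SN2 displacement with inversion at a secondary neopentyl carbon.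

**32 ⇒ 29.** The C3=C4 bond of ring A is cut as an aldol condensation (with the silyl ether restored at C8). The decalin becomes a monocyclic ring B enal tethered to a C2 ketone. Regiochemistry is unambiguous, since the C3 enolate closes a six-membered ring and the C1 enolate only a four-membered one. The demand is enolisation of the ketone toward the neopentyl C3.

**29 ⇒ 28.** C4–C4a is cut back to an enol triflate. An aldehyde cannot be carried through the enolate steps, whereas the triflate is inert to amide bases. The demand is palladium insertion into a tetrasubstituted triflate without touching the alkyl bromide, with the C8 oxygen still masked.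

**28 ⇒ 26 ⇒ 25 ⇒ 23 + 15.** The C1–C2 bond is the convergent cut, dividing the molecule into near-equal halves. C1 is neopentyl, so it is made nucleophilic as an ester enolate; the ester carbonyl is a traceless activator, removed by decarboxylation after oxidation at C2. The demand is that the hindered enolate adds to 15 faster than it deprotonates it, and that oxidation and decarboxylation spare triflate, silyl ether and bromide.

**23 ⇒ 21 ⇒ 19 ⇒ 18 ⇒ 17 ⇒ 16 + 4.** Ring B is simplified by removing the C5 methyl (enolate alkylation), the C8 hydride (enantiotopic-group-selective reduction) and the C8a–C1 bond (dione alkylation). C8a lies between two carbonyl-level carbons, so it is the natural nucleophile of a 2-methyl-1,3-dione. One reagent-controlled reduction then fixes C8 and C8a together. The demand is discrimination of the two carbonyls and hydride delivery anti to the larger arm.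

**15 ⇒ 14 ⇒ 13 ⇒ 12.** The arm is returned to the protected alcohol and C3'–Br to C3'–OH with inversion. The oxygen is needed earlier as the directing group, and the bromide can only be introduced after the hydrogenolysis. The demand is SN2 at a neopentyl cyclopentyl carbon.

**12 ⇒ 11 ⇒ 9 (key).** The C1' methyl is traced to a cyclopropane methylene (C5'–CH2 re-formed), and the cyclopropane to the C1'=C5' olefin (C1'–CH2 and C5'–CH2 cut). A quaternary methyl that must be cis to the C3' oxygen across C2' is best delivered from that oxygen. The quaternary stereocentre is thereby reduced to a trisubstituted olefin plus one carbinol. The demands are complete facial control by the zinc alkoxide and hydrogenolysis of the least hindered cyclopropane bond. The arm oxygen is deliberately blocked as a bulky silyl ether in 9, because a free primary hydroxyl would be a second homoallylic donor able to reach either face.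

**9 ⇒ 8 ⇒ 7 ⇒ 6 ⇒ 3 + 4 ⇒ 1.** The silyl group, the ester oxidation level, the C3' hydride and the C1'–C3 bond are removed in turn. The symmetric dione supplies both functions: one carbonyl becomes the enol triflate that receives the two-carbon arm, the other the carbinol. The demands are a cross-coupling that outruns carbonyl addition and a reduction that treats the quaternary C2' as the large group.

## Other disconnections considered

**Alternative 1:** The cut is C4a–C8a together with C8–Br, closing ring B in one operation.
- **Forward step.** The acyclic (2E,6E)-8-cyano-3,7-dimethylocta-2,6-dienyl acetate A1 would be treated with Et2SBr·SbCl5Br. The bromonium ion at C8=C8a is opened at C8a by the C4a=C5 olefin through a chair, and proton loss would give the cyclised bromide A2.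
- **In favour.** C8–Br and the quaternary C8a are formed together, with bromine equatorial and trans to the C1 arm as a consequence of the E olefin. No substitution at a neopentyl carbon is needed. On this point the alternative is better than the chosen plan, which relies on step 21.
- **Also in favour.** A2 already holds C4 and the C4a=C5 olefin, which the chosen plan assembles in steps 14, 15 and 19. For ring B alone the step economy is better.
- **Against.** The bromonium source is achiral, so A2 would be racemic. Because ring C and the decalin do not communicate, union with an enantiopure ring C piece would give diastereomers, unless a chiral promoter or a resolution is added.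
- **Against.** Proton loss can give exocyclic or trisubstituted olefin isomers.
- **Against.** The nitrile carbon is C2, so C2–C3 must come from a neopentyl C3 organometallic next to C1', a harder union than the enolate aldol of step 16.
- **Comparison.** Mechanistically this is a cationic cascade, against a concerted carbenoid transfer. It leaves the ring C problem (C1', C3') untouched, so it complements the chosen key step without replacing it.

**Alternative 2:** The cut is C2–O and C4a–O, both oxygens coming from O2.
- **Forward step.** The ring A diene A3 (C2=C3–C4=C4a) would take up photochemically generated singlet oxygen in a [4+2] addition anti to the C8a methyl, giving the endoperoxide A4. Base-induced Kornblum–DeLaMare fragmentation would then give the C2 ketone and the C4a hydroxyl.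
- **In favour.** The angular hydroxyl and the enone oxidation level arrive in one late, stereocontrolled and non-acidic operation. The fragmentation is regiochemically unambiguous, since only C2 of the peroxide carries hydrogen. For C4a this is at least the equal of steps 22 and 23, and milder.
- **Against.** C5 must already be the tertiary carbinol, set separately, whereas the chosen end-game sets C4a and C5 as a pair from one olefin.
- **Against.** The homoannular diene must be generated regioselectively from an enone.
- **Against.** Ene reaction at the C1 methylene competes with the cycloaddition.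
- **Comparison.** It is a pericyclic end-game tactic, against electrophilic epoxidation with SN1-like opening, and of similar length. It does not address ring C.

**Alternative 3:** The cut is C1'–C2' of ring C.
- **Forward step.** (S)-Citronellol A5 would be converted into the α-diazo β-keto ester A6. Rh2(OAc)4 would generate a carbenoid at C2' that inserts into the tertiary C1'–H bond with retention, giving the cyclopentanone β-keto ester A7.
- **In favour.** The quaternary C1' is taken from the chiral pool in a single stereospecific step, with no catalyst-controlled reduction and no hydrogenolysis. On the directness of setting C1' it is better than the chosen plan.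
- **Equal.** The C3–C2 arm and a C3' carbonyl are in place, as in the chosen plan.
- **Against.** C2' of A7 carries H and CO2Me and must become CMe2 (methylation, then ester to methyl over several steps).
- **Against.** The C3' ketone must later be reduced to the alcohol cis to the C1' methyl. Its two faces differ only by methyl against a two-carbon chain across C2', so control would be weak. In the chosen plan C3' is set first by reagent control and then dictates C1'.
- **Comparison.** C–H insertion against directed methylene transfer. The overall length to 14 would be similar or greater.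

Key step: step 6

Remark on the chemistry: the sense of both oxazaborolidine reductions is assigned with the large/small model (quaternary α-carbon large). If either ketone responded in the opposite sense, the antipodal catalyst would be used and nothing else changes. Target locants (C1–C8a, C1'–C5') are used for all intermediates. The configurations were cross-checked: (S)-9 leads through (1S,3S,5R)-11 and (1S,3R)-12 to the (1R,3R) bromide of 35.

## Route

Step 1
Reactants: 1 2,2-dimethylcyclopentane-1,3-dione
Product: 3 5,5-dimethyl-4-oxocyclopent-1-en-1-yl trifluoromethanesulfonate, via potassium enolate 2 (not isolated)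
Conditions: KN(SiMe3)2, THF, −78 °C; then PhNTf2, −78 °C to 0 °C
Reagents that add atoms: N-phenylbis(trifluoromethanesulfonimide), O=S(=O)(N(c1ccccc1)S(=O)(=O)C(F)(F)F)C(F)(F)F
Why: Kinetic deprotonation of the non-enolised dione and O-sulfonylation of the enolate (enol triflate formation); C2' is quaternary, so only one enolate and one mono-triflate are possible.

Step 2
Reactants: 3 5,5-dimethyl-4-oxocyclopent-1-en-1-yl trifluoromethanesulfonate; 4 tert-butyl bromoacetate
Product: 6 tert-butyl 2-(5,5-dimethyl-4-oxocyclopent-1-en-1-yl)acetate, via Reformatsky reagent 5 (not isolated)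
Conditions: 4, Zn dust (Me3SiCl-activated), THF, rt; then 3, Pd2(dba)3 (2 mol%), XPhos (8 mol%), THF, rt to 40 °C
Reagents that add atoms: none
Why: Zinc insertion gives the Reformatsky reagent, which couples with the enol triflate under zerovalent palladium catalysis (Negishi-type sp2–sp3 coupling). At this temperature the ketone, shielded by the adjacent CMe2, should not undergo Reformatsky addition.

Step 3
Reactants: 6 tert-butyl 2-(5,5-dimethyl-4-oxocyclopent-1-en-1-yl)acetate
Product: 7 tert-butyl 2-[(4S)-4-hydroxy-5,5-dimethylcyclopent-1-en-1-yl]acetate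
Conditions: (R)-1-methyl-3,3-diphenyltetrahydro-1H,3H-pyrrolo[1,2-c][1,3,2]oxazaborole (15 mol%), BH3·SMe2, THF, −20 °C; MeOH
Reagents that add atoms: none
Why: Corey–Bakshi–Shibata reduction; with the quaternary C2' as the large group and the allylic CH2 as the small one, the (R)-catalyst should give the (S)-carbinol at C3'. The tert-butyl ester is inert to borane at this temperature.

Step 4
Reactants: 7 tert-butyl 2-[(4S)-4-hydroxy-5,5-dimethylcyclopent-1-en-1-yl]acetate
Product: 8 (1S)-3-(2-hydroxyethyl)-2,2-dimethylcyclopent-3-en-1-ol
Conditions: LiAlH4, THF, 0 °C to rt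
Reagents that add atoms: none
Why: Hydride reduction of the ester to the primary alcohol; the C3' stereocentre and the olefin are untouched.

Step 5
Reactants: 8 (1S)-3-(2-hydroxyethyl)-2,2-dimethylcyclopent-3-en-1-ol
Product: 9 (1S)-2,2-dimethyl-3-[2-(triisopropylsilyloxy)ethyl]cyclopent-3-en-1-ol
Conditions: i-Pr3SiCl, imidazole, CH2Cl2, 0 °C
Reagents that add atoms: chlorotriisopropylsilane, CC(C)[Si](Cl)(C(C)C)C(C)C
Why: Selective silylation of the unhindered primary hydroxyl over the neopentyl secondary one; the bulky ether removes the arm oxygen as a competing, face-unselective directing group.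

Step 6
Reactants: 9 (1S)-2,2-dimethyl-3-[2-(triisopropylsilyloxy)ethyl]cyclopent-3-en-1-ol
Product: 11 (1S,3S,5R)-2,2-dimethyl-1-[2-(triisopropylsilyloxy)ethyl]bicyclo[3.1.0]hexan-3-ol, via ethylzinc alkoxide 10 (not isolated)
Conditions: Et2Zn (hexane), CH2Cl2, 0 °C; then CH2I2, 0 °C to rt; aq. NH4Cl
Reagents that add atoms: diiodomethane, ICI
Why: Et2Zn first turns the C3' hydroxyl into the ethylzinc alkoxide 10, and further Et2Zn with CH2I2 gives the iodomethylzinc carbenoid (Furukawa variant of the Simmons–Smith reaction). The carbenoid binds to the alkoxide zinc and transfers CH2 to the C1'=C5' olefin through the butterfly transition state, so C1'–CH2 and C5'–CH2 form in one concerted, suprafacial [2+1] event on the oxygen face. The closest known reaction type is the hydroxyl-directed cyclopropanation of cyclopent-3-en-1-ols to cis-bicyclo[3.1.0]hexan-3-ols. The three-membered ring is closed by this concerted cheletropic addition, not by a stepwise exo or endo closure. C1' and C5' are created together; both are controlled by the C3' stereocentre from step 3 through intramolecular delivery, and their cis fusion follows from the suprafacial addition. Only π-facial selectivity is needed (one olefin, no regiochemical question); it is secured by the ring alkoxide two bonds from either olefin carbon and by the TIPS ether, whose oxygen is too hindered and too weakly basic to carry the reagent to the other face. The gem-dimethyl group at C2' hinders both faces equally, so it should slow the reaction without biasing it.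

Step 7
Reactants: 11 (1S,3S,5R)-2,2-dimethyl-1-[2-(triisopropylsilyloxy)ethyl]bicyclo[3.1.0]hexan-3-ol
Product: 12 (1S,3R)-2,2,3-trimethyl-3-[2-(triisopropylsilyloxy)ethyl]cyclopentan-1-ol
Conditions: H2 (3 atm), PtO2, AcOH, rt
Reagents that add atoms: none
Why: Hydrogenolysis of the cyclopropane over platinum cleaves the least substituted, least hindered bond C5'–CH2, so the former methylene becomes the C1' methyl and stays cis to the C3' hydroxyl. No benzylic or allylic bond competes, and the TIPS ether tolerates acetic acid.

Step 8
Reactants: 12 (1S,3R)-2,2,3-trimethyl-3-[2-(triisopropylsilyloxy)ethyl]cyclopentan-1-ol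
Product: 13 {2-[(1R,3R)-3-bromo-1,2,2-trimethylcyclopentyl]ethoxy}triisopropylsilane
Conditions: CBr4, PPh3, toluene, 0 °C to 60 °C
Reagents that add atoms: carbon tetrabromide, BrC(Br)(Br)Br
Why: Appel reaction; bromide displaces the alkoxyphosphonium group by SN2 with inversion at C3', placing bromine trans to the C1' methyl. A cyclopentane accepts backside attack more readily than a cyclohexane, and the bulky silyl ether oxygen is a poor neighbouring group.

Step 9
Reactants: 13 {2-[(1R,3R)-3-bromo-1,2,2-trimethylcyclopentyl]ethoxy}triisopropylsilane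
Product: 14 2-[(1R,3R)-3-bromo-1,2,2-trimethylcyclopentyl]ethan-1-ol
Conditions: Bu4NF, THF, 0 °C to rt
Reagents that add atoms: none
Why: Fluoride cleaves the primary silyl ether; the hindered secondary bromide should neither eliminate nor be displaced under these conditions.

Step 10
Reactants: 14 2-[(1R,3R)-3-bromo-1,2,2-trimethylcyclopentyl]ethan-1-ol
Product: 15 2-[(1R,3R)-3-bromo-1,2,2-trimethylcyclopentyl]acetaldehyde
Conditions: Dess–Martin periodinane, NaHCO3, CH2Cl2, 0 °C to rt
Reagents that add atoms: none
Why: Dess–Martin oxidation of the primary alcohol to the C2 aldehyde under buffered conditions; there is no stereocentre α to the new carbonyl.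

Step 11
Reactants: 16 2-methylcyclohexane-1,3-dione; 4 tert-butyl bromoacetate
Product: 17 tert-butyl 2-(1-methyl-2,6-dioxocyclohexyl)acetate
Conditions: NaOH (1 equiv), H2O, rt
Reagents that add atoms: none
Why: C-alkylation of the cyclic 1,3-dione enolate; in water, hydrogen bonding to the enolate oxygens suppresses O-alkylation, and the tert-butyl ester resists hydroxide.

Step 12
Reactants: 17 tert-butyl 2-(1-methyl-2,6-dioxocyclohexyl)acetate
Product: 18 tert-butyl 2-[(1R,2R)-2-hydroxy-1-methyl-6-oxocyclohexyl]acetate
Conditions: (S)-1-methyl-3,3-diphenyltetrahydro-1H,3H-pyrrolo[1,2-c][1,3,2]oxazaborole (20 mol%), catecholborane, toluene, −78 °C; pH 7 buffer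
Reagents that add atoms: none
Why: Enantiotopic-group-selective Corey–Bakshi–Shibata reduction of a 2,2-disubstituted 1,3-dione. Hydride is expected on the carbonyl face syn to the small methyl (anti to CH2CO2t-Bu), and the (S)-catalyst selects the carbonyl for which that face gives the (R)-carbinol, fixing C8 (hydroxyl cis to the C1 arm) and C8a together. One equivalent of catecholborane at low temperature limits reduction of the second ketone.

Step 13
Reactants: 18 tert-butyl 2-[(1R,2R)-2-hydroxy-1-methyl-6-oxocyclohexyl]acetate
Product: 19 tert-butyl 2-[(1R,2R)-1-methyl-6-oxo-2-(triethylsilyloxy)cyclohexyl]acetate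
Conditions: Et3SiCl, imidazole, DMAP (cat.), DMF, 0 °C to rt
Reagents that add atoms: chlorotriethylsilane, CC[Si](Cl)(CC)CC
Why: Silylation under weakly basic conditions that avoid retro-aldol opening of the β-hydroxy ketone; the ether masks the C8 oxygen through the enolate steps.

Step 14
Reactants: 19 tert-butyl 2-[(1R,2R)-1-methyl-6-oxo-2-(triethylsilyloxy)cyclohexyl]acetate
Product: 21 tert-butyl 2-[(1R,2R)-1,5-dimethyl-6-oxo-2-(triethylsilyloxy)cyclohexyl]acetate, via lithium enolate 20 (not isolated)
Conditions: LiN(i-Pr)2, THF, −78 °C; then MeI, DMPU, −78 to −20 °C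
Reagents that add atoms: iodomethane, CI
Why: Ketone enolate alkylation; C8a is quaternary, so C5 is the only enolisable ketone position, and the ketone is deprotonated before the less acidic neopentyl ester CH2. The C5 configuration is irrelevant because C5 becomes sp2 in the next step.

Step 15
Reactants: 21 tert-butyl 2-[(1R,2R)-1,5-dimethyl-6-oxo-2-(triethylsilyloxy)cyclohexyl]acetate
Product: 23 tert-butyl 2-[(1R,6R)-1,3-dimethyl-6-(triethylsilyloxy)-2-(trifluoromethanesulfonyloxy)cyclohex-2-en-1-yl]acetate, via potassium enolate 22 (not isolated)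
Conditions: KN(SiMe3)2, THF, −78 to 0 °C; then PhNTf2, −78 °C to rt
Reagents that add atoms: N-phenylbis(trifluoromethanesulfonimide), O=S(=O)(N(c1ccccc1)S(=O)(=O)C(F)(F)F)C(F)(F)F
Why: Removal of the remaining C5 hydrogen and O-sulfonylation give the only possible enol triflate, C4a(OTf)=C5; this is the usual entry to tetrasubstituted cyclohexenyl triflates from 2,2,6-trisubstituted cyclohexanones.

Step 16
Reactants: 23 tert-butyl 2-[(1R,6R)-1,3-dimethyl-6-(triethylsilyloxy)-2-(trifluoromethanesulfonyloxy)cyclohex-2-en-1-yl]acetate; 15 2-[(1R,3R)-3-bromo-1,2,2-trimethylcyclopentyl]acetaldehyde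
Product: 25 tert-butyl 4-[(1R,3R)-3-bromo-1,2,2-trimethylcyclopentyl]-2-[(1R,6R)-1,3-dimethyl-6-(triethylsilyloxy)-2-(trifluoromethanesulfonyloxy)cyclohex-2-en-1-yl]-3-hydroxybutanoate, via lithium enolate 24 (not isolated)
Conditions: 23, LiN(i-Pr)2, THF, −78 °C; then 15, −78 °C; aq. NH4Cl at −78 °C
Reagents that add atoms: none
Why: Lithium ester enolate aldol addition forms C1–C2; 23 holds no ketone, and the enol triflate and silyl ether are inert to the amide base at −78 °C. The mixture at C1 and C2 is of no consequence, since both centres are planarised or lose their substituent later. The C8 oxygen is a silyl ether and not a bromide, so the enolate cannot close a cyclopropane by 1,3-elimination.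

Step 17
Reactants: 25 tert-butyl 4-[(1R,3R)-3-bromo-1,2,2-trimethylcyclopentyl]-2-[(1R,6R)-1,3-dimethyl-6-(triethylsilyloxy)-2-(trifluoromethanesulfonyloxy)cyclohex-2-en-1-yl]-3-hydroxybutanoate
Product: 26 tert-butyl 4-[(1R,3R)-3-bromo-1,2,2-trimethylcyclopentyl]-2-[(1R,6R)-1,3-dimethyl-6-(triethylsilyloxy)-2-(trifluoromethanesulfonyloxy)cyclohex-2-en-1-yl]-3-oxobutanoate
Conditions: Dess–Martin periodinane, NaHCO3, CH2Cl2, rt
Reagents that add atoms: none
Why: Dess–Martin oxidation of the β-hydroxy ester sets the C2 ketone under buffered conditions that leave the silyl ether, triflate and bromide alone.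

Step 18
Reactants: 26 tert-butyl 4-[(1R,3R)-3-bromo-1,2,2-trimethylcyclopentyl]-2-[(1R,6R)-1,3-dimethyl-6-(triethylsilyloxy)-2-(trifluoromethanesulfonyloxy)cyclohex-2-en-1-yl]-3-oxobutanoate
Product: 28 (5R,6R)-6-{3-[(1R,3R)-3-bromo-1,2,2-trimethylcyclopentyl]-2-oxopropyl}-2,6-dimethyl-5-(triethylsilyloxy)cyclohex-1-en-1-yl trifluoromethanesulfonate, via β-keto acid 27 (not isolated)
Conditions: Me3SiOTf, 2,6-lutidine, CH2Cl2, 0 °C; pH 7 buffer; then toluene, 60 °C
Reagents that add atoms: none
Why: Silyl triflate with a hindered base converts the tert-butyl ester into the silyl ester with loss of 2-methylpropene and spares the silyl ether. Aqueous work-up gives the β-keto acid, which decarboxylates on warming through the cyclic six-membered transition state, leaving C1 as CH2.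

Step 19
Reactants: 28 (5R,6R)-6-{3-[(1R,3R)-3-bromo-1,2,2-trimethylcyclopentyl]-2-oxopropyl}-2,6-dimethyl-5-(triethylsilyloxy)cyclohex-1-en-1-yl trifluoromethanesulfonate
Product: 29 (5R,6S)-6-{3-[(1R,3R)-3-bromo-1,2,2-trimethylcyclopentyl]-2-oxopropyl}-2,6-dimethyl-5-(triethylsilyloxy)cyclohex-1-ene-1-carbaldehyde
Conditions: Pd(OAc)2 (5 mol%), dppp (6 mol%), Et3N, CO/H2 (1:1, 10 bar), DMF, 70 °C
Reagents that add atoms: carbon monoxide, [C-]#[O+]
Why: Palladium-catalysed reductive carbonylation (formylation) of an enol triflate: oxidative addition, CO insertion, then hydrogenolysis of the acyl palladium. Phosphine-ligated zerovalent palladium does not insert into unactivated secondary alkyl bromides, and the C8 oxygen is kept silylated so that it cannot trap the acyl palladium as a lactone.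

Step 20
Reactants: 29 (5R,6S)-6-{3-[(1R,3R)-3-bromo-1,2,2-trimethylcyclopentyl]-2-oxopropyl}-2,6-dimethyl-5-(triethylsilyloxy)cyclohex-1-ene-1-carbaldehyde
Product: 32 (8R,8aS)-3-[(1R,3R)-3-bromo-1,2,2-trimethylcyclopentyl]-8-hydroxy-5,8a-dimethyl-6,7,8,8a-tetrahydronaphthalen-2(1H)-one, via aldol adduct 30 (not isolated), via silyl dienone 31 (not isolated)
Conditions: NaOMe (0.3 equiv), MeOH, 0 °C to rt; then 1 M HCl, rt
Reagents that add atoms: none
Why: Intramolecular aldol condensation of a 1,5-keto aldehyde: the C3 enolate adds to C4 to close the six-membered ring A (the C1 enolate could only give a four-membered ring), and E1cB loss of water gives the linear dienone. Acidification then removes the triethylsilyl group; no stereocentre is formed or endangered.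

Step 21
Reactants: 32 (8R,8aS)-3-[(1R,3R)-3-bromo-1,2,2-trimethylcyclopentyl]-8-hydroxy-5,8a-dimethyl-6,7,8,8a-tetrahydronaphthalen-2(1H)-one
Product: 33 (8S,8aS)-8-bromo-3-[(1R,3R)-3-bromo-1,2,2-trimethylcyclopentyl]-5,8a-dimethyl-6,7,8,8a-tetrahydronaphthalen-2(1H)-one
Conditions: CBr4, PPh3, CH2Cl2, 0 °C to rt
Reagents that add atoms: carbon tetrabromide, BrC(Br)(Br)Br
Why: Appel reaction with inversion at C8: the hydroxyl trans to the C8a methyl becomes the equatorial bromide cis to it. The hindered dienone carbonyl should not take part.

Step 22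
Reactants: 33 (8S,8aS)-8-bromo-3-[(1R,3R)-3-bromo-1,2,2-trimethylcyclopentyl]-5,8a-dimethyl-6,7,8,8a-tetrahydronaphthalen-2(1H)-one
Product: 34 (4aR,5S,8S,8aS)-8-bromo-3-[(1R,3R)-3-bromo-1,2,2-trimethylcyclopentyl]-4a,5-epoxy-5,8a-dimethyl-4a,5,6,7,8,8a-hexahydronaphthalen-2(1H)-one
Conditions: m-CPBA, NaHCO3, CH2Cl2, 0 °C
Reagents that add atoms: 3-chloroperbenzoic acid, OOC(=O)c1cccc(Cl)c1
Why: Prilezhaev epoxidation is expected at the electron-richer tetrasubstituted γ,δ-olefin C4a=C5 and not at the α,β-olefin. Attack anti to the pseudo-axial C8a methyl and the C8 bromine puts both C–O bonds on the face opposite the angular methyl, which sets C4a.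

Step 23
Reactants: 34 (4aR,5S,8S,8aS)-8-bromo-3-[(1R,3R)-3-bromo-1,2,2-trimethylcyclopentyl]-4a,5-epoxy-5,8a-dimethyl-4a,5,6,7,8,8a-hexahydronaphthalen-2(1H)-one
Product: 35 (4aR,5R,8S,8aS)-8-bromo-3-[(1R,3R)-3-bromo-1,2,2-trimethylcyclopentyl]-4a,5-dihydroxy-5,8a-dimethyl-4a,5,6,7,8,8a-hexahydronaphthalen-2(1H)-one
Conditions: HClO4 (aq., cat.), THF/H2O, 0 °C to rt
Reagents that add atoms: water, O
Why: Acid-catalysed epoxide hydrolysis: the C5–O bond ionises (a plain tertiary centre, whereas positive charge at C4a would be conjugated with the electron-poor enone) and water attacks C5 anti to the departing oxygen. This trans-diaxial opening (Fürst–Plattner rule) should give the C5 hydroxyl cis and the C4a hydroxyl trans to the C8a methyl, the pattern known from ring-fusion epoxides of steroids.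

## Compound list

1 | 2,2-dimethylcyclopentane-1,3-dione | CC1(C)C(=O)CCC1=O | starting material
2 | potassium enolate of 1 | CC1(C)C(=O)CC=C1O[K] | intermediate
3 | 5,5-dimethyl-4-oxocyclopent-1-en-1-yl trifluoromethanesulfonate | CC1(C)C(=O)CC=C1OS(=O)(=O)C(F)(F)F | intermediate
4 | tert-butyl bromoacetate | CC(C)(C)OC(=O)CBr | starting material
5 | (2-tert-butoxy-2-oxoethyl)zinc bromide | CC(C)(C)OC(=O)C[Zn]Br | intermediate
6 | tert-butyl 2-(5,5-dimethyl-4-oxocyclopent-1-en-1-yl)acetate | CC1(C)C(=O)CC=C1CC(=O)OC(C)(C)C | intermediate
7 | tert-butyl 2-[(4S)-4-hydroxy-5,5-dimethylcyclopent-1-en-1-yl]acetate | CC1(C)[C@@H](O)CC=C1CC(=O)OC(C)(C)C | intermediate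
8 | (1S)-3-(2-hydroxyethyl)-2,2-dimethylcyclopent-3-en-1-ol | CC1(C)[C@@H](O)CC=C1CCO | intermediate
9 | (1S)-2,2-dimethyl-3-[2-(triisopropylsilyloxy)ethyl]cyclopent-3-en-1-ol | CC1(C)[C@@H](O)CC=C1CCO[Si](C(C)C)(C(C)C)C(C)C | intermediate
10 | ethylzinc alkoxide of 9 | CC1(C)[C@@H](O[Zn]CC)CC=C1CCO[Si](C(C)C)(C(C)C)C(C)C | intermediate
11 | (1S,3S,5R)-2,2-dimethyl-1-[2-(triisopropylsilyloxy)ethyl]bicyclo[3.1.0]hexan-3-ol (cyclopropane CH2 cis to OH) | CC1(C)[C@@H](O)C[C@H]2C[C@@]12CCO[Si](C(C)C)(C(C)C)C(C)C | intermediate
12 | (1S,3R)-2,2,3-trimethyl-3-[2-(triisopropylsilyloxy)ethyl]cyclopentan-1-ol (OH cis to the 3-methyl) | CC1(C)[C@@H](O)CC[C@]1(C)CCO[Si](C(C)C)(C(C)C)C(C)C | intermediate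
13 | {2-[(1R,3R)-3-bromo-1,2,2-trimethylcyclopentyl]ethoxy}triisopropylsilane (Br trans to the 1-methyl) | CC1(C)[C@H](Br)CC[C@]1(C)CCO[Si](C(C)C)(C(C)C)C(C)C | intermediate
14 | 2-[(1R,3R)-3-bromo-1,2,2-trimethylcyclopentyl]ethan-1-ol | CC1(C)[C@H](Br)CC[C@]1(C)CCO | intermediate
15 | 2-[(1R,3R)-3-bromo-1,2,2-trimethylcyclopentyl]acetaldehyde | CC1(C)[C@H](Br)CC[C@]1(C)CC=O | intermediate
16 | 2-methylcyclohexane-1,3-dione | CC1C(=O)CCCC1=O | starting material
17 | tert-butyl 2-(1-methyl-2,6-dioxocyclohexyl)acetate | CC1(CC(=O)OC(C)(C)C)C(=O)CCCC1=O | intermediate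
18 | tert-butyl 2-[(1R,2R)-2-hydroxy-1-methyl-6-oxocyclohexyl]acetate (OH cis to the acetate arm) | O=C1CCC[C@@H](O)[C@@]1(C)CC(=O)OC(C)(C)C | intermediate
19 | tert-butyl 2-[(1R,2R)-1-methyl-6-oxo-2-(triethylsilyloxy)cyclohexyl]acetate | O=C1CCC[C@@H](O[Si](CC)(CC)CC)[C@@]1(C)CC(=O)OC(C)(C)C | intermediate
20 | lithium enolate of 19 | [Li]OC1=CCC[C@@H](O[Si](CC)(CC)CC)[C@@]1(C)CC(=O)OC(C)(C)C | intermediate
21 | tert-butyl 2-[(1R,2R)-1,5-dimethyl-6-oxo-2-(triethylsilyloxy)cyclohexyl]acetate (both C5 epimers) | O=C1C(C)CC[C@@H](O[Si](CC)(CC)CC)[C@@]1(C)CC(=O)OC(C)(C)C | intermediate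
22 | potassium enolate of 21 | [K]OC1=C(C)CC[C@@H](O[Si](CC)(CC)CC)[C@@]1(C)CC(=O)OC(C)(C)C | intermediate
23 | tert-butyl 2-[(1R,6R)-1,3-dimethyl-6-(triethylsilyloxy)-2-(trifluoromethanesulfonyloxy)cyclohex-2-en-1-yl]acetate | O=S(=O)(OC1=C(C)CC[C@@H](O[Si](CC)(CC)CC)[C@@]1(C)CC(=O)OC(C)(C)C)C(F)(F)F | intermediate
24 | lithium ester enolate of 23 | [Li]OC(OC(C)(C)C)=C[C@]1(C)[C@H](O[Si](CC)(CC)CC)CCC(C)=C1OS(=O)(=O)C(F)(F)F | intermediate
25 | tert-butyl 4-[(1R,3R)-3-bromo-1,2,2-trimethylcyclopentyl]-2-[(1R,6R)-1,3-dimethyl-6-(triethylsilyloxy)-2-(trifluoromethanesulfonyloxy)cyclohex-2-en-1-yl]-3-hydroxybutanoate (mixture at C2 and C3 of the chain) | CC1(C)[C@H](Br)CC[C@]1(C)CC(O)C(C(=O)OC(C)(C)C)[C@]1(C)[C@H](O[Si](CC)(CC)CC)CCC(C)=C1OS(=O)(=O)C(F)(F)F | intermediate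
26 | tert-butyl 4-[(1R,3R)-3-bromo-1,2,2-trimethylcyclopentyl]-2-[(1R,6R)-1,3-dimethyl-6-(triethylsilyloxy)-2-(trifluoromethanesulfonyloxy)cyclohex-2-en-1-yl]-3-oxobutanoate | CC1(C)[C@H](Br)CC[C@]1(C)CC(=O)C(C(=O)OC(C)(C)C)[C@]1(C)[C@H](O[Si](CC)(CC)CC)CCC(C)=C1OS(=O)(=O)C(F)(F)F | intermediate
27 | β-keto acid corresponding to 26 | CC1(C)[C@H](Br)CC[C@]1(C)CC(=O)C(C(=O)O)[C@]1(C)[C@H](O[Si](CC)(CC)CC)CCC(C)=C1OS(=O)(=O)C(F)(F)F | intermediate
28 | (5R,6R)-6-{3-[(1R,3R)-3-bromo-1,2,2-trimethylcyclopentyl]-2-oxopropyl}-2,6-dimethyl-5-(triethylsilyloxy)cyclohex-1-en-1-yl trifluoromethanesulfonate | CC1(C)[C@H](Br)CC[C@]1(C)CC(=O)C[C@]1(C)[C@H](O[Si](CC)(CC)CC)CCC(C)=C1OS(=O)(=O)C(F)(F)F | intermediate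
29 | (5R,6S)-6-{3-[(1R,3R)-3-bromo-1,2,2-trimethylcyclopentyl]-2-oxopropyl}-2,6-dimethyl-5-(triethylsilyloxy)cyclohex-1-ene-1-carbaldehyde | CC1(C)[C@H](Br)CC[C@]1(C)CC(=O)C[C@]1(C)[C@H](O[Si](CC)(CC)CC)CCC(C)=C1C=O | intermediate
30 | (8R,8aS)-3-[(1R,3R)-3-bromo-1,2,2-trimethylcyclopentyl]-4-hydroxy-5,8a-dimethyl-8-(triethylsilyloxy)-3,4,6,7,8,8a-hexahydronaphthalen-2(1H)-one (aldol adduct, C3 and C4 unassigned) | CC1(C)[C@H](Br)CC[C@]1(C)C1C(O)C2=C(C)CC[C@@H](O[Si](CC)(CC)CC)[C@@]2(C)CC1=O | intermediate
31 | (8R,8aS)-3-[(1R,3R)-3-bromo-1,2,2-trimethylcyclopentyl]-5,8a-dimethyl-8-(triethylsilyloxy)-6,7,8,8a-tetrahydronaphthalen-2(1H)-one | CC1(C)[C@H](Br)CC[C@]1(C)C1=CC2=C(C)CC[C@@H](O[Si](CC)(CC)CC)[C@@]2(C)CC1=O | intermediate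
32 | (8R,8aS)-3-[(1R,3R)-3-bromo-1,2,2-trimethylcyclopentyl]-8-hydroxy-5,8a-dimethyl-6,7,8,8a-tetrahydronaphthalen-2(1H)-one (OH trans to the 8a-methyl) | CC1(C)[C@H](Br)CC[C@]1(C)C1=CC2=C(C)CC[C@@H](O)[C@@]2(C)CC1=O | intermediate
33 | (8S,8aS)-8-bromo-3-[(1R,3R)-3-bromo-1,2,2-trimethylcyclopentyl]-5,8a-dimethyl-6,7,8,8a-tetrahydronaphthalen-2(1H)-one (Br cis to the 8a-methyl) | CC1(C)[C@H](Br)CC[C@]1(C)C1=CC2=C(C)CC[C@H](Br)[C@@]2(C)CC1=O | intermediate
34 | (4aR,5S,8S,8aS)-8-bromo-3-[(1R,3R)-3-bromo-1,2,2-trimethylcyclopentyl]-4a,5-epoxy-5,8a-dimethyl-4a,5,6,7,8,8a-hexahydronaphthalen-2(1H)-one (epoxide anti to the 8a-methyl) | CC1(C)[C@H](Br)CC[C@]1(C)C1=C[C@]2(O3)[C@]3(C)CC[C@H](Br)[C@@]2(C)CC1=O | intermediate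
35 | (4aR,5R,8S,8aS)-8-bromo-3-[(1R,3R)-3-bromo-1,2,2-trimethylcyclopentyl]-4a,5-dihydroxy-5,8a-dimethyl-4a,5,6,7,8,8a-hexahydronaphthalen-2(1H)-one | CC1(C)[C@H](Br)CC[C@]1(C)C1=C[C@]2(O)[C@](C)(O)CC[C@H](Br)[C@@]2(C)CC1=O | target

## Step count and least certain steps

Total: 23 steps. Longest linear sequence: 18 steps (steps 1–10, then 16–23); ring B (steps 11–15) joins at step 16.

**Step 6 (key step).** The most likely failure is slow methylene transfer to a trisubstituted olefin flanked by the gem-dimethyl carbon. Forcing conditions would then let a non-directed background addition erode the facial selectivity. The fallback ties the carbon covalently to the C3' oxygen. It sets out from 9, which is acylated with the acid chloride of glyoxylic acid p-toluenesulfonylhydrazone and treated with Et3N to give the diazoacetate of 9 F1. Rh2(OAc)4 in CH2Cl2 should then effect intramolecular cyclopropanation to the tricyclic cyclopropane lactone F2, in which the tether forces the new carbon onto the oxygen face. Reduction with i-Bu2AlH gives the lactol F3, and its open hydroxy aldehyde form is decarbonylated with RhCl(PPh3)3 (Tsuji–Wilkinson decarbonylation, retention at the cyclopropane carbon). The sequence comes back to the route at 11.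

**Step 21.** The activated C8 oxygen is axial and anti-periplanar both to a C7 hydrogen and to the C8a methyl. E2 elimination or a 1,2-methyl shift can therefore outrun the slow backside attack at this neopentyl carbon. The fallback separates activation from displacement. It sets out from 32, which is converted with ClCH2SO2Cl and pyridine into the chloromethanesulfonate of 32 F4, a compact, non-ionising leaving group. Displacement with LiBr in DMPU should give inversion and returns to the route at 33.

**Step 8.** The same competition applies at C3': elimination to the cyclopentene, Wagner–Meerwein methyl shift, or capture of the activated carbon by the arm oxygen in place of clean inversion. The fallback sets out from 12, which gives the chloromethanesulfonate of 12 F5. Treatment with LiBr in DMPU then returns to the route at 13.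

**Step 23.** Ionisation at C5 may be followed by proton loss to an allylic alcohol, or by a pinacol-type shift, in place of capture by water. The fallback replaces water in mineral acid by a carboxylic acid that is both the proton source and the nucleophile. It sets out from 34, which in formic acid at 0 °C should open to the C5 formate of 35 F6. Mild methanolysis (KHCO3, MeOH) then returns to the route at 35.

**Step 16.** Proton transfer from aldehyde 15 to the congested enolate, or retro-aldol of the crowded adduct on warming, could limit the union. The fallback changes the bond-forming event to an acylation. It sets out from 14, which is oxidised (TEMPO, PhI(OAc)2, aqueous MeCN) to 2-[(1R,3R)-3-bromo-1,2,2-trimethylcyclopentyl]acetic acid F7. F7 is converted (carbonyldiimidazole, MeNHOMe·HCl) into its N-methoxy-N-methylamide F8. Addition of enolate 24 to F8 gives a stable tetrahedral adduct that releases the β-keto ester on work-up; this returns to the route at 26 and omits step 17.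

## Further compounds

F1 | step 6 | (1S)-2,2-dimethyl-3-[2-(triisopropylsilyloxy)ethyl]cyclopent-3-en-1-yl diazoacetate | CC1(C)[C@@H](OC(=O)C=[N+]=[N-])CC=C1CCO[Si](C(C)C)(C(C)C)C(C)C
F2 | step 6 | tricyclic lactone: 11 with its cyclopropane carbon joined through C(=O) to the C3' oxygen | CC1(C)[C@@H](O3)C[C@H]2[C@@H](C3=O)[C@@]12CCO[Si](C(C)C)(C(C)C)C(C)C
F3 | step 6 | lactol from reduction of F2 | CC1(C)[C@@H](O3)C[C@H]2[C@@H](C3O)[C@@]12CCO[Si](C(C)C)(C(C)C)C(C)C
F4 | step 21 | chloromethanesulfonate of 32 | CC1(C)[C@H](Br)CC[C@]1(C)C1=CC2=C(C)CC[C@@H](OS(=O)(=O)CCl)[C@@]2(C)CC1=O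
F5 | step 8 | chloromethanesulfonate of 12 | CC1(C)[C@@H](OS(=O)(=O)CCl)CC[C@]1(C)CCO[Si](C(C)C)(C(C)C)C(C)C
F6 | step 23 | C5 formate of 35 | CC1(C)[C@H](Br)CC[C@]1(C)C1=C[C@]2(O)[C@](C)(OC=O)CC[C@H](Br)[C@@]2(C)CC1=O
F7 | step 16 | 2-[(1R,3R)-3-bromo-1,2,2-trimethylcyclopentyl]acetic acid | CC1(C)[C@H](Br)CC[C@]1(C)CC(=O)O
F8 | step 16 | 2-[(1R,3R)-3-bromo-1,2,2-trimethylcyclopentyl]-N-methoxy-N-methylacetamide | CC1(C)[C@H](Br)CC[C@]1(C)CC(=O)N(C)OC
A1 | alternative 1 | (2E,6E)-8-cyano-3,7-dimethylocta-2,6-dien-1-yl acetate | CC(=O)OC/C=C(\C)CC/C=C(\C)CC#N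
A2 | alternative 1 | ring B bromide with C4a=C5 olefin, C4 acetate and C1–C2 nitrile arm | CC(=O)OCC1=C(C)CC[C@H](Br)[C@@]1(C)CC#N
A3 | alternative 2 | ring A 2,4(4a)-diene with the C5 carbinol and both bromides in place | CC1(C)[C@H](Br)CC[C@]1(C)C1=CC[C@]2(C)[C@@H](Br)CC[C@@](C)(O)C2=C1
A4 | alternative 2 | C2,C4a-endoperoxide | CC1(C)[C@H](Br)CC[C@]1(C)C1=C[C@]2(OO3)[C@](C)(O)CC[C@H](Br)[C@@]2(C)C[C@H]13
A5 | alternative 3 | (S)-citronellol | CC(C)=CCC[C@H](C)CCO
A6 | alternative 3 | methyl (6S)-8-(tert-butyldimethylsilyloxy)-2-diazo-6-methyl-3-oxooctanoate | COC(=O)C(=[N+]=[N-])C(=O)CC[C@H](C)CCO[Si](C)(C)C(C)(C)C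
A7 | alternative 3 | ring C cyclopentanone β-keto ester with quaternary C1' | COC(=O)C1C(=O)CC[C@]1(C)CCO[Si](C)(C)C(C)(C)C
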